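**Plan**
- Retrosynthesis: the C9 alcohol is traced back to a carboxylic acid and the Cb–H bond to a benzylic C–O bond. The cis pair C9/Cb on the oxolane O1–C2(aryl)–C3(C9)–C4(Cb)–C5 is thereby tied into a fused γ-lactone C9(=O)–O–Cb(aryl).
- The oxolane is then cut at C2–C3 and C4–C5 together: C2–O1–C5 is a carbonyl ylide ArCH=O(+)–CH2(−), and C3=C4 is the alkene of a (5R)-5-aryl butenolide. This is possible because Cb of the target is a plain CH2 para to a phenol, so a stereocentre parked there can be erased by hydrogenolysis.
- Forward: the butenolide ring arises first (vinyl addition, lipase acryloylation, ring-closing metathesis). The oxolane ring follows by (3+2) cycloaddition; the lactone is then opened reductively and the acid reduced.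
- Stereochemistry: the lipase selects the (R)-carbinol. Its aryl group sends the ylide to the opposite face (C3, C4), cis fusion gives the cis C9/Cb pair, and an exo aryl group gives the 2,3-trans relation (C2).

Key step: step 5

Labels: the oxolane atoms of 13 are O1, C2 (trimethoxyphenyl), C3 (bears C9), C4 (bears Cb) and C5; in 8, C9 is the lactone carbonyl, C3=C4 the alkene and Cb the aryl-bearing carbon.
Assumption: the lipase shows its usual size preference with 1-arylallyl alcohols (aryl large, vinyl medium), so the (R)-carbinol is the one acylated.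

**Step 1**
Reactants: 1 3,4,5-trimethoxybenzaldehyde; 2 (trimethylsilyl)methanol
Product: 3 5-{chloro[(trimethylsilyl)methoxy]methyl}-1,2,3-trimethoxybenzene (racemic)
Conditions: HCl (g), CaCl2, CH2Cl2, 0 °C; filtered, concentrated, used crude
Reagents that add atoms: hydrogen chloride, Cl
Why: Hemiacetal formation and chloride capture of the derived oxocarbenium ion (the classical aldehyde–alcohol–HCl α-chloro ether synthesis) should give 3, with 1 driven to full conversion by excess 2 and HCl because leftover aldehyde would later trap the ylide; the racemic stereocentre becomes the planar ylide carbon.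

**Step 2**
Reactants: 4 4-(benzyloxy)-3-methoxybenzaldehyde
Product: 5 rac-1-[4-(benzyloxy)-3-methoxyphenyl]prop-2-en-1-ol
Conditions: CH2=CHMgBr, THF, −78 to 0 °C; aq. NH4Cl
Reagents that add atoms: vinylmagnesium bromide, C=C[Mg]Br
Why: Grignard 1,2-addition to an aryl aldehyde is routine, the benzyl ether is inert, and the racemic carbinol is resolved in the next step (a neutral work-up avoids allylic transposition of this electron-rich benzylic alcohol).

**Step 3**
Reactants: 5 rac-1-[4-(benzyloxy)-3-methoxyphenyl]prop-2-en-1-ol; 6 ethenyl prop-2-enoate (vinyl acrylate)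
Product: 7 (1R)-1-[4-(benzyloxy)-3-methoxyphenyl]prop-2-en-1-yl prop-2-enoate
Conditions: Novozym 435 (immobilised Candida antarctica lipase B), toluene, 30 °C, run to about half conversion
Reagents that add atoms: none
Why: Lipase-catalysed kinetic resolution by irreversible transesterification (the vinyl alcohol released tautomerises to acetaldehyde): the enzyme acylates the enantiomer shaped like (R)-1-phenylethanol, here (R)-5, so 7 forms directly with the (1R) configuration while (S)-5 stays behind and is removed by chromatography.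

**Step 4**
Reactants: 7 (1R)-1-[4-(benzyloxy)-3-methoxyphenyl]prop-2-en-1-yl prop-2-enoate
Product: 8 (5R)-5-[4-(benzyloxy)-3-methoxyphenyl]furan-2(5H)-one
Conditions: second-generation Grubbs catalyst RuCl2(=CHPh)(PCy3)(H2IMes) (5 mol%), CH2Cl2, 40 °C, high dilution
Reagents that add atoms: none
Why: Ring-closing metathesis of an allyl acrylate to a five-membered unsaturated lactone is well established with this NHC-bearing catalyst, loss of ethene drives it, and the carbinol stereocentre is not involved.

**Step 5**
Reactants: 8 (5R)-5-[4-(benzyloxy)-3-methoxyphenyl]furan-2(5H)-one; 3 5-{chloro[(trimethylsilyl)methoxy]methyl}-1,2,3-trimethoxybenzene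
Product: 10 (1R,2R,5S,6R)-6-[4-(benzyloxy)-3-methoxyphenyl]-2-(3,4,5-trimethoxyphenyl)-3,7-dioxabicyclo[3.3.0]octan-8-one, via carbonyl ylide 9 (not isolated)
Conditions: CsF (dried), MeCN, rt; 3 in excess, added slowly
Reagents that add atoms: none
Why: Chloride ionisation of 3 gives the (E)-oxocarbenium ion ArCH=O(+)–CH2SiMe3, and fluoride attack on silicon releases the non-stabilised carbonyl ylide 9 with its aryl group in the outside position. The closest known reaction type is the (3+2) cycloaddition of such fluoride-generated carbonyl ylides to acrylates, maleates and other electron-poor alkenes; a γ-aryl butenolide belongs to the same class but has not been tried. The oxolane is closed in one concerted, suprafacial, intermolecular (3+2) event that forms C2–C3 and C4–C5 together, so the new ring is necessarily cis-fused to the lactone. C3 and C4 are set by approach of the dipole to the face of 8 opposite the aryl group on Cb, and C2 by an exo transition state in which the lactone ring points away from the ylide oxygen and the outside aryl group ends trans to C9. The step needs regio-, facial and exo selectivity: the CH2 terminus has the larger HOMO coefficient and is the smaller end, so it should bond to the β carbon next to crowded Cb, the Cb aryl group shields one face, and avoiding an aryl/carbonyl clash favours exo. Slow addition of excess 3 keeps the ylide dilute and shortens the exposure of the base-sensitive γ-hydrogen of 8 to fluoride.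

**Step 6**
Reactants: 10 (1R,2R,5S,6R)-6-[4-(benzyloxy)-3-methoxyphenyl]-2-(3,4,5-trimethoxyphenyl)-3,7-dioxabicyclo[3.3.0]octan-8-one
Product: 12 (2R,3R,4S)-4-[(4-hydroxy-3-methoxyphenyl)methyl]-2-(3,4,5-trimethoxyphenyl)oxolane-3-carboxylic acid, via phenol lactone 11 (not isolated)
Conditions: H2 (1 atm), 10% Pd/C, EtOAc, rt; stopped once 11 is consumed
Reagents that add atoms: none
Why: Heterogeneous hydrogenolysis removes the aryl benzyl ether and then cleaves the lactone Cb–O bond, a benzylic ester C–O bond para to the freed phenol and so more labile than the C2–O1 alkyl ether; Cb becomes CH2 and C2, C3 and C4 are untouched.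

**Step 7**
Reactants: 12 (2R,3R,4S)-4-[(4-hydroxy-3-methoxyphenyl)methyl]-2-(3,4,5-trimethoxyphenyl)oxolane-3-carboxylic acid
Product: 13 [(2R,3S,4S)-4-[(4-hydroxy-3-methoxyphenyl)methyl]-2-(3,4,5-trimethoxyphenyl)oxolan-3-yl]methanol
Conditions: BH3·SMe2 (excess), THF, 0 °C to rt; then MeOH
Reagents that add atoms: none
Why: Chemoselective borane reduction of a carboxylic acid through its acyloxyborane; the phenol only forms a borate that methanol cleaves, the oxolane ether is inert, and no stereocentre is at risk.

**Compound list**
1 | 3,4,5-trimethoxybenzaldehyde | COc1cc(C=O)cc(OC)c1OC | starting material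
2 | (trimethylsilyl)methanol | C[Si](C)(C)CO | starting material
3 | 5-{chloro[(trimethylsilyl)methoxy]methyl}-1,2,3-trimethoxybenzene (racemic) | ClC(OC[Si](C)(C)C)c1cc(OC)c(OC)c(OC)c1 | intermediate
4 | 4-(benzyloxy)-3-methoxybenzaldehyde | O=Cc1ccc(OCc2ccccc2)c(OC)c1 | starting material
5 | rac-1-[4-(benzyloxy)-3-methoxyphenyl]prop-2-en-1-ol | C=CC(O)c1ccc(OCc2ccccc2)c(OC)c1 | intermediate
6 | ethenyl prop-2-enoate (vinyl acrylate) | C=CC(=O)OC=C | starting material
7 | (1R)-1-[4-(benzyloxy)-3-methoxyphenyl]prop-2-en-1-yl prop-2-enoate | C=CC(=O)O[C@H](C=C)c1ccc(OCc2ccccc2)c(OC)c1 | intermediate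
8 | (5R)-5-[4-(benzyloxy)-3-methoxyphenyl]furan-2(5H)-one | O=C1C=C[C@H](c2ccc(OCc3ccccc3)c(OC)c2)O1 | intermediate
9 | carbonyl ylide (E)-3,4,5-(MeO)3C6H2–CH=O(+)–CH2(−) | [CH2-]/[O+]=C/c1cc(OC)c(OC)c(OC)c1 | intermediate (not isolated)
10 | (1R,2R,5S,6R)-6-[4-(benzyloxy)-3-methoxyphenyl]-2-(3,4,5-trimethoxyphenyl)-3,7-dioxabicyclo[3.3.0]octan-8-one | O=C1O[C@@H](c2ccc(OCc3ccccc3)c(OC)c2)[C@@H]2CO[C@@H](c3cc(OC)c(OC)c(OC)c3)[C@H]12 | intermediate
11 | (1R,2R,5S,6R)-6-(4-hydroxy-3-methoxyphenyl)-2-(3,4,5-trimethoxyphenyl)-3,7-dioxabicyclo[3.3.0]octan-8-one | O=C1O[C@@H](c2ccc(O)c(OC)c2)[C@@H]2CO[C@@H](c3cc(OC)c(OC)c(OC)c3)[C@H]12 | intermediate (not isolated)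
12 | (2R,3R,4S)-4-[(4-hydroxy-3-methoxyphenyl)methyl]-2-(3,4,5-trimethoxyphenyl)oxolane-3-carboxylic acid | COc1cc(C[C@@H]2CO[C@@H](c3cc(OC)c(OC)c(OC)c3)[C@@H]2C(=O)O)ccc1O | intermediate
13 | [(2R,3S,4S)-4-[(4-hydroxy-3-methoxyphenyl)methyl]-2-(3,4,5-trimethoxyphenyl)oxolan-3-yl]methanol | COc1cc(C[C@@H]2CO[C@@H](c3cc(OC)c(OC)c(OC)c3)[C@@H]2CO)ccc1O | target

**Count**
Total: 7 steps. Longest linear sequence: 6 steps (4 to 13, steps 2 to 7); step 1 is a one-step side branch.

**Steps most likely to fail**

1. Step 5. The lactone may enter endo (giving the 2,3-cis isomer), the ylide may add in the reverse orientation, or fluoride may deprotonate the γ position of 8 and erode its configuration before it is trapped.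
Fallback, setting out from 8 and returning at 10: the same two bonds are made one after the other without fluoride. Benzophenone-sensitised irradiation (350 nm) of 8 in methanol should add a hydroxymethyl radical to the β carbon anti to the aryl group and give (4S,5R)-5-[4-(benzyloxy)-3-methoxyphenyl]-4-(hydroxymethyl)oxolan-2-one F1, which carries the C4–C5 bond. Alkylation of its hydroxyl group with chloro ether 3 and i-Pr2NEt in CH2Cl2 should give the mixed acetal (4S,5R)-5-[4-(benzyloxy)-3-methoxyphenyl]-4-({(3,4,5-trimethoxyphenyl)[(trimethylsilyl)methoxy]methoxy}methyl)oxolan-2-one F2. Me3SiOTf and Et3N in CH2Cl2 (−78 to 0 °C) should first form the ketene silyl acetal trimethyl{[(4S,5R)-5-[4-(benzyloxy)-3-methoxyphenyl]-4-({(3,4,5-trimethoxyphenyl)[(trimethylsilyl)methoxy]methoxy}methyl)-4,5-dihydrofuran-2-yl]oxy}silane F3. The same Lewis acid then ionises the acetal to the oxocarbenium ion ArCH=O(+)–C5H2, and C3 attacks it in an intramolecular Mukaiyama-type addition that forms C2–C3 and gives 10. Orientation is fixed by connectivity, the ring can only close cis, and the aryl group is again expected on the convex face.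

2. Step 1. Conversion of the aromatic aldehyde may stay incomplete and the α-chloro ether may hydrolyse on handling; either way aldehyde 1 reaches step 5 and consumes the ylide as a dioxolane.
Fallback, setting out from 1 and 2 and returning at 3: acetalisation (2 in excess, cat. p-TsOH, toluene, azeotropic removal of water) should give 5-{bis[(trimethylsilyl)methoxy]methyl}-1,2,3-trimethoxybenzene F4, which is stable and can be purified. Acetyl chloride with a trace of SOCl2 (CH2Cl2, rt) then exchanges one alkoxy group for chloride (acetal-to-chloro-ether exchange) and gives 3 under anhydrous conditions, with only a volatile acetate as co-product.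

3. Step 6. Hydrogenolysis may run on into the C2–O1 benzylic ether, or the lactone C–O cleavage may stall at the phenol stage.
Fallback, setting out from 10 and returning at 12: the hydrogenation over 10% Pd/C in EtOAc is stopped as soon as the aryl benzyl ether is gone, and phenol lactone 11 is isolated. NaBH4 in aqueous NaOH/EtOH at rt then lets the phenoxide expel the lactone carboxylate (1,6-elimination) to form the para-quinone methide (2R,3R,4S)-4-[(3-methoxy-4-oxocyclohexa-2,5-dien-1-ylidene)methyl]-2-(3,4,5-trimethoxyphenyl)oxolane-3-carboxylic acid F5 (present as its carboxylate). Borohydride reduces it at the exocyclic carbon, and acidification gives 12. Only the para-hydroxybenzylic C–O bond can react this way, so C2–O1 is not at risk.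

**Further compounds**
F1 | step 5 | (4S,5R)-5-[4-(benzyloxy)-3-methoxyphenyl]-4-(hydroxymethyl)oxolan-2-one | O=C1O[C@@H](c2ccc(OCc3ccccc3)c(OC)c2)[C@H](CO)C1
F2 | step 5 | (4S,5R)-5-[4-(benzyloxy)-3-methoxyphenyl]-4-({(3,4,5-trimethoxyphenyl)[(trimethylsilyl)methoxy]methoxy}methyl)oxolan-2-one (both acetal epimers) | O=C1O[C@@H](c2ccc(OCc3ccccc3)c(OC)c2)[C@H](COC(OC[Si](C)(C)C)c2cc(OC)c(OC)c(OC)c2)C1
F3 | step 5 | trimethyl{[(4S,5R)-5-[4-(benzyloxy)-3-methoxyphenyl]-4-({(3,4,5-trimethoxyphenyl)[(trimethylsilyl)methoxy]methoxy}methyl)-4,5-dihydrofuran-2-yl]oxy}silane | C[Si](C)(C)OC1=C[C@@H](COC(OC[Si](C)(C)C)c2cc(OC)c(OC)c(OC)c2)[C@H](c2ccc(OCc3ccccc3)c(OC)c2)O1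
F4 | step 1 | 5-{bis[(trimethylsilyl)methoxy]methyl}-1,2,3-trimethoxybenzene | COc1cc(C(OC[Si](C)(C)C)OC[Si](C)(C)C)cc(OC)c1OC
F5 | step 6 | (2R,3R,4S)-4-[(3-methoxy-4-oxocyclohexa-2,5-dien-1-ylidene)methyl]-2-(3,4,5-trimethoxyphenyl)oxolane-3-carboxylic acid | COC1=CC(=C[C@@H]2CO[C@@H](c3cc(OC)c(OC)c(OC)c3)[C@@H]2C(=O)O)C=CC1=O
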